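**Retrosynthetic overview**
1. Target 14 ⇐ chelation-controlled 5-O-demethylation of 13 ⇐ hydrogenolysis of the 2'-O-benzyl ether of flavonol 12.
2. Flavonol 12 ⇐ C3-hydroxylation of flavone 10 (dioxirane epoxidation, then acid-induced epoxide opening).
3. Flavone 10 ⇐ oxidative cyclisation of 2'-hydroxychalcone 8; the pyranone C ring is the only ring built.
4. Chalcone 8 ⇐ intermolecular Claisen–Schmidt aldol condensation (key C–C bond) of A-ring ketone 4 with B-ring aldehyde 6.
5. 4 ⇐ 3,4,5-trimethoxyphenol (O-methylation, then Friedel–Crafts acetylation with ortho-demethylation); 6 ⇐ 2-hydroxy-4-methoxybenzaldehyde. Both benzene rings are bought.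

Assumption: the target has no stereocentre, so there is no enantiomer to control. The only stereo-element on the route is the E alkene of 8; transient intermediates 7, 9 and 11 are racemic. Simple reagents (MeI, AcCl, BnBr, DMDO) are not numbered.

**Route**

Step 1
Reactants: 1 3,4,5-trimethoxyphenol
Product: 2 1,2,3,5-tetramethoxybenzene
Conditions: MeI (1.5 equiv), K2CO3 (2 equiv), acetone, reflux, 12 h
Reagents that add atoms: iodomethane, CI
Why: Williamson O-methylation of the only phenol is clean and gives a symmetric arene whose two free positions are equivalent.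

Step 2
Reactants: 2 1,2,3,5-tetramethoxybenzene
Product: 4 1-(2-hydroxy-3,4,6-trimethoxyphenyl)ethan-1-one, via 1-(2,3,4,6-tetramethoxyphenyl)ethan-1-one 3 (not isolated)
Conditions: AcCl (1.2 equiv), AlCl3 (2.5 equiv), Et2O, 0 °C → rt, 24 h; then ice/2 M HCl
Reagents that add atoms: acetyl chloride, CC(Cl)=O
Why: Friedel–Crafts acylation occurs at the only (symmetry-equivalent) free position, and the AlCl3–carbonyl chelate then cleaves the more crowded ortho-methoxy group (flanked by C=O and OMe), leaving the hydrogen-bonded 2-OH that later becomes the ring oxygen next to the future 8-OMe.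

Step 3
Reactants: 5 2-hydroxy-4-methoxybenzaldehyde
Product: 6 2-(benzyloxy)-4-methoxybenzaldehyde
Conditions: BnBr (1.1 equiv), K2CO3 (1.5 equiv), DMF, 60 °C, 4 h
Reagents that add atoms: benzyl bromide, BrCc1ccccc1
Why: Williamson benzylation masks the B-ring phenol, which would otherwise deactivate the aldehyde as its phenoxide, with a group stable to base, I2/DMSO and dioxirane and removable by hydrogenolysis.

Step 4
Reactants: 4 1-(2-hydroxy-3,4,6-trimethoxyphenyl)ethan-1-one; 6 2-(benzyloxy)-4-methoxybenzaldehyde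
Product: 8 (E)-3-[2-(benzyloxy)-4-methoxyphenyl]-1-(2-hydroxy-3,4,6-trimethoxyphenyl)prop-2-en-1-one, via β-hydroxy ketone 7 (not isolated)
Conditions: 50% aq. KOH (10 equiv), EtOH, rt, 48 h; then cold 2 M HCl to pH 3
Reagents that add atoms: none
Why: Claisen–Schmidt aldol condensation of the methyl ketone enolate with the non-enolisable aldehyde, followed by E1cB dehydration of the racemic aldol 7, gives the thermodynamically favoured E enone, and any flavanone formed by partial cyclisation is converted in step 5 anyway.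

Step 5
Reactants: 8 (E)-3-[2-(benzyloxy)-4-methoxyphenyl]-1-(2-hydroxy-3,4,6-trimethoxyphenyl)prop-2-en-1-one
Product: 10 2-[2-(benzyloxy)-4-methoxyphenyl]-5,7,8-trimethoxy-4H-chromen-4-one, via flavanone 9 (not isolated)
Conditions: I2 (10 mol%), DMSO, 130 °C, 3 h; then aq. Na2S2O3
Reagents that add atoms: none
Why: Iodine-catalysed oxidative cyclisation (oxa-Michael ring closure to racemic flavanone 9, α-iodination and loss of HI, with DMSO re-oxidising HI) reliably gives flavones from 6'-alkoxy-2'-hydroxychalcones, which are the substrates that tend to give aurones under peroxide conditions.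

Step 6
Reactants: 10 2-[2-(benzyloxy)-4-methoxyphenyl]-5,7,8-trimethoxy-4H-chromen-4-one
Product: 12 2-[2-(benzyloxy)-4-methoxyphenyl]-3-hydroxy-5,7,8-trimethoxy-4H-chromen-4-one, via flavone 2,3-epoxide 11 (not isolated)
Conditions: DMDO (ca. 0.08 M in acetone, 3 equiv), CH2Cl2, 0 °C → rt, 12 h; evaporate; p-TsOH·H2O (0.1 equiv), CH2Cl2, rt, 1 h
Reagents that add atoms: dimethyldioxirane, CC1(C)OO1
Why: Dioxirane epoxidation of the enol-ether-like C2=C3 bond gives racemic epoxide 11, which opens under acid at C2 (oxocarbenium stabilised) and loses H-3 to give the achiral 3-hydroxyflavone, so no stereocentre remains.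

Step 7
Reactants: 12 2-[2-(benzyloxy)-4-methoxyphenyl]-3-hydroxy-5,7,8-trimethoxy-4H-chromen-4-one
Product: 13 3-hydroxy-2-(2-hydroxy-4-methoxyphenyl)-5,7,8-trimethoxy-4H-chromen-4-one
Conditions: H2 (1 atm), 10% Pd/C, EtOAc/MeOH 1:1, rt, 3 h
Reagents that add atoms: none
Why: Catalytic hydrogenolysis cleaves the aryl benzyl ether under neutral conditions, leaving the methyl ethers and the tetrasubstituted vinylogous-ester C2=C3 bond untouched.

Step 8
Reactants: 13 3-hydroxy-2-(2-hydroxy-4-methoxyphenyl)-5,7,8-trimethoxy-4H-chromen-4-one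
Product: 14 3,5-dihydroxy-2-(2-hydroxy-4-methoxyphenyl)-7,8-dimethoxy-4H-chromen-4-one (3,5,2'-trihydroxy-7,8,4'-trimethoxyflavone)
Conditions: anhydrous AlCl3 (5 equiv), MeCN, rt → 50 °C, monitored by TLC; then 2% aq. HCl, 60 °C, 30 min
Reagents that add atoms: none
Why: Chelation-controlled Lewis-acid demethylation, in which aluminium bridges C4=O and the peri 5-OMe in a six-membered chelate so that chloride removes only that methyl group, spares the 7-, 8- and 4'-OMe groups, and the mild, non-protic conditions avoid Wessely–Moser isomerisation.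

**Compound list**
1 | 3,4,5-trimethoxyphenol | COc1cc(O)cc(OC)c1OC | starting material
2 | 1,2,3,5-tetramethoxybenzene | COc1cc(OC)c(OC)c(OC)c1 | intermediate
3 | 1-(2,3,4,6-tetramethoxyphenyl)ethan-1-one | CC(=O)c1c(OC)cc(OC)c(OC)c1OC | intermediate
4 | 1-(2-hydroxy-3,4,6-trimethoxyphenyl)ethan-1-one | CC(=O)c1c(OC)cc(OC)c(OC)c1O | intermediate
5 | 2-hydroxy-4-methoxybenzaldehyde | COc1ccc(C=O)c(O)c1 | starting material
6 | 2-(benzyloxy)-4-methoxybenzaldehyde | COc1ccc(C=O)c(OCc2ccccc2)c1 | intermediate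
7 | rac-3-[2-(benzyloxy)-4-methoxyphenyl]-3-hydroxy-1-(2-hydroxy-3,4,6-trimethoxyphenyl)propan-1-one (racemic) | COc1ccc(C(O)CC(=O)c2c(OC)cc(OC)c(OC)c2O)c(OCc2ccccc2)c1 | intermediate
8 | (E)-3-[2-(benzyloxy)-4-methoxyphenyl]-1-(2-hydroxy-3,4,6-trimethoxyphenyl)prop-2-en-1-one | COc1ccc(/C=C/C(=O)c2c(OC)cc(OC)c(OC)c2O)c(OCc2ccccc2)c1 | intermediate
9 | rac-2-[2-(benzyloxy)-4-methoxyphenyl]-5,7,8-trimethoxychroman-4-one (racemic) | COc1ccc(C2CC(=O)c3c(OC)cc(OC)c(OC)c3O2)c(OCc2ccccc2)c1 | intermediate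
10 | 2-[2-(benzyloxy)-4-methoxyphenyl]-5,7,8-trimethoxy-4H-chromen-4-one | COc1ccc(-c2cc(=O)c3c(OC)cc(OC)c(OC)c3o2)c(OCc2ccccc2)c1 | intermediate
11 | rac-2-[2-(benzyloxy)-4-methoxyphenyl]-2,3-epoxy-5,7,8-trimethoxychroman-4-one (racemic, cis-fused epoxide) | COc1ccc(C23OC2C(=O)c2c(OC)cc(OC)c(OC)c2O3)c(OCc2ccccc2)c1 | intermediate
12 | 2-[2-(benzyloxy)-4-methoxyphenyl]-3-hydroxy-5,7,8-trimethoxy-4H-chromen-4-one | COc1ccc(-c2oc3c(OC)c(OC)cc(OC)c3c(=O)c2O)c(OCc2ccccc2)c1 | intermediate
13 | 3-hydroxy-2-(2-hydroxy-4-methoxyphenyl)-5,7,8-trimethoxy-4H-chromen-4-one | COc1ccc(-c2oc3c(OC)c(OC)cc(OC)c3c(=O)c2O)c(O)c1 | intermediate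
14 | 3,5-dihydroxy-2-(2-hydroxy-4-methoxyphenyl)-7,8-dimethoxy-4H-chromen-4-one | COc1ccc(-c2oc3c(OC)c(OC)cc(O)c3c(=O)c2O)c(O)c1 | target

**Step count and risk**
Total steps: 8. Longest linear sequence: 7 steps (1 → 2 → 4 → 8 → 10 → 12 → 13 → 14; the aldehyde branch is one step).

Most likely to fail, first: step 4 (aldol condensation). The ketone is flanked by two ortho oxygens and reacts as a phenoxide-enolate, and the aldehyde is electron-rich and ortho-substituted, so conversion may stall. The fallback sets out from 6 and 4 and comes back at flavone 10, replacing the aldol by an intermolecular Claisen-type C-acylation. Pinnick oxidation of 6 (NaClO2, NaH2PO4, 2-methyl-2-butene, t-BuOH/H2O) gives 2-(benzyloxy)-4-methoxybenzoic acid F1. Oxalyl chloride with catalytic DMF in CH2Cl2 converts it into 2-(benzyloxy)-4-methoxybenzoyl chloride F2. Ketone 4 is deprotonated with LiHMDS (3.2 equiv, THF, −78 °C) and acylated on carbon by F2 to give 1-[2-(benzyloxy)-4-methoxyphenyl]-3-(2-hydroxy-3,4,6-trimethoxyphenyl)propane-1,3-dione F3. Cyclodehydration of F3 (catalytic p-TsOH, toluene, reflux) gives 10 directly, so step 5 is also bypassed.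

Second: step 6 (dioxirane hydroxylation). The electrophilic oxidant may attack the electron-rich rings or the benzylic ether before the C2=C3 bond is consumed. The fallback sets out from chalcone 8 and comes back at flavonol 12, using a nucleophilic oxidant instead. Algar–Flynn–Oyamada oxidation of 8 (30% H2O2, aq. NaOH, MeOH, 0 °C → rt) proceeds through rac-trans-2-[2-(benzyloxy)-4-methoxyphenyl]-3-hydroxy-5,7,8-trimethoxychroman-4-one F4, which is dehydrogenated in the same pot to 12. The aurone by-product expected from a 6'-methoxychalcone would be removed by chromatography.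

Third: step 8 (selective 5-O-demethylation). The free 3-OH and 2'-OH compete for the Lewis acid, and over-reaction could cleave the 8-OMe. The fallback sets out from flavone 10 and comes back at target 14. It moves the demethylation to the flavone stage, where only the C4=O/5-OMe chelate exists, and makes hydrogenolysis the last step. BCl3 with pentamethylbenzene (CH2Cl2, −78 → 0 °C) cleaves the 5-OMe and the benzyl ether of 10 to give 5-hydroxy-2-(2-hydroxy-4-methoxyphenyl)-7,8-dimethoxy-4H-chromen-4-one F5. Double benzylation (BnBr, K2CO3, cat. KI, DMF, 80 °C) gives 5-(benzyloxy)-2-[2-(benzyloxy)-4-methoxyphenyl]-7,8-dimethoxy-4H-chromen-4-one F6. DMDO converts F6 into rac-5-(benzyloxy)-2-[2-(benzyloxy)-4-methoxyphenyl]-2,3-epoxy-7,8-dimethoxychroman-4-one F7, and catalytic p-TsOH opens this to 5-(benzyloxy)-2-[2-(benzyloxy)-4-methoxyphenyl]-3-hydroxy-7,8-dimethoxy-4H-chromen-4-one F8. Hydrogenolysis of F8 (H2, Pd/C, EtOAc/MeOH) removes both benzyl groups and gives 14.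

**Further compounds**
F1 | step 4 | 2-(benzyloxy)-4-methoxybenzoic acid | COc1ccc(C(=O)O)c(OCc2ccccc2)c1
F2 | step 4 | 2-(benzyloxy)-4-methoxybenzoyl chloride | COc1ccc(C(=O)Cl)c(OCc2ccccc2)c1
F3 | step 4 | 1-[2-(benzyloxy)-4-methoxyphenyl]-3-(2-hydroxy-3,4,6-trimethoxyphenyl)propane-1,3-dione | COc1ccc(C(=O)CC(=O)c2c(OC)cc(OC)c(OC)c2O)c(OCc2ccccc2)c1
F4 | step 6 | rac-trans-(2R*,3R*)-2-[2-(benzyloxy)-4-methoxyphenyl]-3-hydroxy-5,7,8-trimethoxychroman-4-one (racemic; one enantiomer drawn) | COc1ccc([C@@H]2[C@H](C(=O)c3c(OC)cc(OC)c(OC)c3O2)O)c(OCc2ccccc2)c1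
F5 | step 8 | 5-hydroxy-2-(2-hydroxy-4-methoxyphenyl)-7,8-dimethoxy-4H-chromen-4-one | COc1ccc(-c2cc(=O)c3c(O)cc(OC)c(OC)c3o2)c(O)c1
F6 | step 8 | 5-(benzyloxy)-2-[2-(benzyloxy)-4-methoxyphenyl]-7,8-dimethoxy-4H-chromen-4-one | COc1ccc(-c2cc(=O)c3c(OCc4ccccc4)cc(OC)c(OC)c3o2)c(OCc2ccccc2)c1
F7 | step 8 | rac-5-(benzyloxy)-2-[2-(benzyloxy)-4-methoxyphenyl]-2,3-epoxy-7,8-dimethoxychroman-4-one (racemic, cis-fused epoxide) | COc1ccc(C23OC2C(=O)c2c(OCc4ccccc4)cc(OC)c(OC)c2O3)c(OCc2ccccc2)c1
F8 | step 8 | 5-(benzyloxy)-2-[2-(benzyloxy)-4-methoxyphenyl]-3-hydroxy-7,8-dimethoxy-4H-chromen-4-one | COc1ccc(-c2oc3c(OC)c(OC)cc(OCc4ccccc4)c3c(=O)c2O)c(OCc2ccccc2)c1
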